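A closed, stirred vessel of constant volume holds free monomer, initiator and transfer agent, and the flasks below differ in their temperature and its timing.

| setting | ash | maple | alder | oak |
|---|---|---|---|---|
| free monomer | 5.0 mM | 5.0 mM | 5.0 mM | 5.0 mM |
| transfer agent | 0.0500 mM | 0.0500 mM | 0.0500 mM | 0.0500 mM |
| initiator | 1 mol% | 1 mol% | 1 mol% | 1 mol% |
| time | 20 s | 20 s | 20 s | 20 s |
| remark | at 25 °C until 15 s, from then on at 85 °C |  |  |  |
| temperature |  | 55 °C | 25 °C | 85 °C |

    living end + transfer agent → dead chain (k1 = 400 M⁻¹ s⁻¹, Ea1 = 45.0 kJ mol⁻¹)
    free monomer + initiator → living end + monomer in chains (k2 = 35 M⁻¹ s⁻¹, Ea2 = 46.0 kJ mol⁻¹)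
    free monomer + living end → monomer in chains + living end, rate k3*[living end]*[free monomer] (k3 = 8900 M⁻¹ s⁻¹, Ea3 = 9.00 kJ mol⁻¹)
    living end + living end ⇌ resting dimer (K4 = 11000 M⁻¹, k4 = 1000 M⁻¹ s⁻¹, Ea4 = 41.0 kJ mol⁻¹, ΔH4 = 36.0 kJ mol⁻¹)
    free monomer → uncatalysed product (k5 = 0.0052 s⁻¹, Ea5 = 96.0 kJ mol⁻¹)
    (constants at 25 °C)

- a doubled species enters its step squared and goes two at a time
- the constants hold at 25 °C; other temperatures follow from the activation energies and enthalpies

- the flask that comes out highest in amount of monomer in chains, in percent of the free monomer charged, or "all alike" when all lie within 1.5 percentage points (ash / maple / alder / oak / all alike)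
- monomer in chains at the end, in percent of the free monomer charged, ash
- monomer in chains at the end, in percent of the free monomer charged, maple
- monomer in chains at the end, in percent of the free monomer charged, alder
- monomer in chains at the end, in percent of the free monomer charged, oak

What do you compare first? Two rates on the same free monomer at one moment: chain growth, whose constant multiplies the living end, against the uncatalysed step, whose constant stands by itself. They are equal when the living end equals the uncatalysed constant divided by the growth constant, which is 5.84 × 10⁻⁴ mM at 25 °C, 0.0145 mM at 55 °C and 0.209 mM at 85 °C. I carry this quantity, the break-even living end. At any moment the selectivity between these two steps, the share of their joint flow that goes by growth, is the living end divided by the sum of the living end and the break-even amount.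

And how much living end can there be? Each initiator gives one, so the ceiling is 0.0500 mM.

What shares does that give? With the living end at its ceiling, the share is 98.8% at 25 °C, 77.6% at 55 °C and 19.3% at 85 °C.

But do the living ends stand at the ceiling? No, they start from zero. In alder, an initiator lasts 5.71 s on average at the starting monomer. In oak, free monomer lasts 0.293 s on average against the uncatalysed step, not much longer than the 0.255 s an initiator lasts there at the starting monomer. So I expect the ends in oak to arrive while the monomer is already leaving, and I put oak well under its ceiling share.

Then what of alder and ash, which share a history until 15 s? I guess a living end of 0.0250 mM, half of the ceiling. That makes a pseudo-first-order rate of 0.223 s⁻¹, which I start after the cold initiator time. On that guess, free monomer left is 12.7% at the change of temperature and 4.16% at the end of alder. Taking the cold ceiling share, I put alder at about 94.7%. Letting the remainder in ash go at the hot ceiling share, I put ash at about 88.8%. My order is alder highest, then ash, maple and oak.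

The forecast names alder, with 94.5% in alder, 91.2% in ash, 56% in maple and 7.5% in oak, and says “Alder therefore keeps the most monomer in chains”.

The simulation gives 93.9% in alder, 90.4% in ash, 57.3% in maple and 7.43% in oak, so alder stands highest.

Oak ends under its ceiling share. The neighbouring flask repeats oak with 20 mM of free monomer and the same initiator loading. Its temperature is unchanged, so its break-even living end is still 0.209 mM, while its ceiling rises to 0.200 mM. The ceiling share becomes 48.9%. The neighbouring flask ends with 70.9% as uncatalysed product and 29.1% as monomer in chains.

Its constants come from no measurement; the rest is arithmetic.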